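**Strategy.** Ring A is made last. The disconnection removes the C5/C7-dioxygenated benzene ring (C4a, C5, C6, C7, C8, C8a) from a finished ring C, a 4-pyranone whose weakly aromatic C4a=C8a enol-ether double bond acts as the vinyl partner of a diazoketone–ynol ether benzannulation. In one operation a pyranonyl ketene, formed by a Wolff shift, takes up benzyl ethynyl ether and the resulting cyclobutenone reorganises electrocyclically. This forges C8–C8a, C5–C6, C7–C8 and C4a–C5 and releases O5 as a chelated phenol beside benzylated O7 and MOM-masked O3. The precursor is a comenic acid-derived 2-aryl-3-(methoxymethoxy)-4-pyranone carrying a diazoacetyl group at pyranone C6 (the future C8a).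

Key step: step 6

Assumption: the target is taken in the hydrogen sulfate (acid) form as drawn; the sulfate monoester is carried as its potassium salt and protonated only in the last operation, cold, because aryl hydrogen sulfates hydrolyse on prolonged exposure to acid.

Numbering remark: pyranone numbering is used for compounds 1–9; flavone numbering (ring A = C4a–C8a, ring C = pyranone) is used for the atoms formed in step 6 and for compounds 18–27.

Step 1
Reactants: 1 comenic acid (5-hydroxy-4-oxo-4H-pyran-2-carboxylic acid)
Product: 2 6-bromo-5-hydroxy-4-oxo-4H-pyran-2-carboxylic acid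
Conditions: Br2 (1.0 equiv), H2O, 20 °C
Reagents that add atoms: bromine, BrBr
Why: Electrophilic bromination of the enol (SEAr-type substitution) goes to C6, the only ring CH activated by the adjacent 5-hydroxyl and the position beside the ring oxygen, as is typical of kojic- and comenic-type pyranones, and one equivalent of bromine limits oxidative degradation.

Step 2
Reactants: 2 6-bromo-5-hydroxy-4-oxo-4H-pyran-2-carboxylic acid
Product: 3 methoxymethyl 6-bromo-5-(methoxymethoxy)-4-oxo-4H-pyran-2-carboxylate
Conditions: MOMCl (2.4 equiv), i-Pr2NEt, DMF, 0 to 20 °C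
Reagents that add atoms: chloromethyl methyl ether, COCCl
Why: A single Williamson-type O-alkylation turns the carboxylate into a MOM ester and the acidic enol into a MOM ether, so the future O3 is masked as a base-stable acetal while the acid is held as an ester that mild hydroxide removes later.

Step 3
Reactants: 3 methoxymethyl 6-bromo-5-(methoxymethoxy)-4-oxo-4H-pyran-2-carboxylate; 4 4-(benzyloxy)phenylboronic acid
Product: 7 6-(4-(benzyloxy)phenyl)-5-(methoxymethoxy)-4-oxo-4H-pyran-2-carboxylic acid, via biaryl MOM ester 5 (not isolated), via lithium carboxylate 6 (not isolated)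
Conditions: Pd(PPh3)4 (5 mol %), K3PO4, 1,4-dioxane, 85 °C; then LiOH, H2O, 20 °C; 1 M HCl (0 °C) to pH 2, rapid extraction
Reagents that add atoms: lithium hydroxide, [Li+].[OH-]
Why: Suzuki–Miyaura coupling at the C6–Br bond, which is activated towards oxidative addition like a vinylogous acyl bromide, installs the future ring B, and saponification of the MOM ester in the same pot frees the acid while the MOM ether and the benzyl ether are inert to base.

Step 4
Reactants: 7 6-(4-(benzyloxy)phenyl)-5-(methoxymethoxy)-4-oxo-4H-pyran-2-carboxylic acid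
Product: 9 2-(4-(benzyloxy)phenyl)-6-(2-diazoacetyl)-3-(methoxymethoxy)-4H-pyran-4-one, via mixed isobutyl carbonic anhydride 8 (not isolated)
Conditions: i-BuOCOCl, N-methylmorpholine, THF, −15 °C; then CH2N2 (3 equiv, Et2O), −15 to 0 °C
Reagents that add atoms: diazomethane, C=[N+]=[N-]
Why: Acylation of diazomethane by a mixed carbonic anhydride (the diazoketone stage of the Arndt–Eistert sequence) occurs at the more electrophilic pyranone acyl carbon and avoids the HCl-generating acid chloride route, so the MOM acetal is preserved.

Step 5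
Reactants: 10 benzyl alcohol; 11 trichloroethylene
Product: 17 benzyl ethynyl ether, via potassium benzyloxide 12 (not isolated), via dichloroacetylene 13 (not isolated), via benzyl (E)-1,2-dichlorovinyl ether 14 (not isolated), via benzyl chloroethynyl ether 15 (not isolated), via lithium (benzyloxy)ethynide 16 (not isolated)
Conditions: KH, THF, 0 °C; Cl2C=CHCl, −50 to 20 °C; then n-BuLi (2.4 equiv), −78 to −40 °C; MeOH, −78 °C; kept cold as a stock solution
Reagents that add atoms: none
Why: In the Greene ynol ether synthesis the alkoxide adds anti to dichloroacetylene generated in situ from trichloroethylene to give the (E)-dichlorovinyl ether, and n-BuLi then effects dehydrochlorination and chlorine–lithium exchange to the lithium acetylide, which methanol protonates.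

Step 6
Reactants: 9 2-(4-(benzyloxy)phenyl)-6-(2-diazoacetyl)-3-(methoxymethoxy)-4H-pyran-4-one; 17 benzyl ethynyl ether
Product: 22 7-(benzyloxy)-2-(4-(benzyloxy)phenyl)-5-hydroxy-3-(methoxymethoxy)-4H-chromen-4-one, via pyranonylketene 18 (not isolated), via pyranonylcyclobutenone 19 (not isolated), via dienylketene 20 (not isolated), via keto tautomer 21 (not isolated)
Conditions: 17 (2.5 equiv), ClCH2CH2Cl (degassed, 0.02 M), hν (405–450 nm LED), 15 °C; excess 17 removed in vacuo below 25 °C; then PhMe, 80 °C
Reagents that add atoms: none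
Why: Light expels N2 and the pyranonyl group shifts to the former diazo carbon (Wolff rearrangement, new C8–C8a bond) to give ketene 18, whose electrophilic carbonyl carbon (the future C5) is attacked by the nucleophilic CH terminus of the ynol ether in a [2+2] cycloaddition that forms C5–C6 and C7–C8 and so places the benzyloxy carbon at C7 of cyclobutenone 19. On warming, 19 opens by reversible conrotatory 4π cleavage of its C5–C8 bond to dienylketene 20, and the geometry with the pyranone cis to the ketene arm is drained by a thermal disrotatory 6π electrocyclization that closes ring A across the C4a=C8a bond (new C4a–C5 bond), after which enolisation of the β-diketone 21 aromatises the ring and leaves the C5 hydroxyl hydrogen-bonded to the C4 carbonyl. The closest known reaction type is the Danheiser benzannulation in its diazoketone form, established for α,β-unsaturated, aryl and heteroaryl diazomethyl ketones with alkoxy- and siloxyalkynes; the 4-pyranone double bond is a new member of that substrate class and, being only weakly aromatic, should give up its double bond more readily than the benzene or furan rings known to take part. No stereocenter survives, because the sp3 carbons of 19 (C8) and 21 (C4a) both end as aromatic carbons. Two regiochemical choices must come out right: the polarisation of the ynol ether fixes the cycloaddition, and C8a carries only one carbon neighbour (C4a), so the ketene has a single position on which to close. Near-visible light is chosen to reach the n→π* band of the diazoketone while staying clear of the aryl-pyranone absorption, and the cycloaddition is completed at 15 °C before any heating because benzyl alkynyl ethers rearrange sigmatropically above about 60 °C.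

Step 7
Reactants: 22 7-(benzyloxy)-2-(4-(benzyloxy)phenyl)-5-hydroxy-3-(methoxymethoxy)-4H-chromen-4-one
Product: 23 7-(benzyloxy)-2-(4-(benzyloxy)phenyl)-3,5-dihydroxy-4H-chromen-4-one
Conditions: HCl (3 M in MeOH), THF, 40 °C
Reagents that add atoms: none
Why: Acid-catalysed methanolysis of the MOM acetal (transacetalisation to dimethoxymethane) frees O3, while benzyl aryl ethers and the chromone are inert to dilute methanolic HCl.

Step 8
Reactants: 23 7-(benzyloxy)-2-(4-(benzyloxy)phenyl)-3,5-dihydroxy-4H-chromen-4-one
Product: 25 potassium 7-(benzyloxy)-2-(4-(benzyloxy)phenyl)-5-hydroxy-4-oxo-4H-chromen-3-yl sulfate, via pyridinium sulfate 24 (not isolated)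
Conditions: SO3·pyridine (3 equiv), pyridine, 40 °C; then KOH, MeOH, 0 °C, to pH 8
Reagents that add atoms: sulfur trioxide–pyridine complex, [O-]S(=O)(=O)[n+]1ccccc1; potassium hydroxide, [K+].[OH-]
Why: O-Sulfation with the SO3·pyridine complex takes place at the enolic 3-hydroxyl, whereas the 5-hydroxyl is held in a six-membered hydrogen bond to the C4 carbonyl and is the least nucleophilic hydroxyl of a flavonol, and O7 and O4' are blocked as benzyl ethers.

Step 9
Reactants: 25 potassium 7-(benzyloxy)-2-(4-(benzyloxy)phenyl)-5-hydroxy-4-oxo-4H-chromen-3-yl sulfate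
Product: 27 kaempferol 3-O-sulfate (5,7-dihydroxy-2-(4-hydroxyphenyl)-4-oxo-4H-chromen-3-yl hydrogen sulfate), via potassium kaempferol 3-O-sulfate 26 (not isolated)
Conditions: H2 (1 atm), 10% Pd/C, MeOH/THF, 20 °C; filter; 0.1 M HCl (1.0 equiv), 0 °C; C18 desalting, freeze-drying
Reagents that add atoms: none
Why: Catalytic hydrogenolysis cleaves both benzyl aryl ethers without reducing the tetrasubstituted C2=C3 bond or the sulfate monoester salt, and one equivalent of cold dilute acid then only protonates the sulfate.

**Compound list**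

1 | comenic acid (5-hydroxy-4-oxo-4H-pyran-2-carboxylic acid) | O=C(O)c1cc(=O)c(O)co1 | starting material
2 | 6-bromo-5-hydroxy-4-oxo-4H-pyran-2-carboxylic acid | O=C(O)c1cc(=O)c(O)c(Br)o1 | intermediate
3 | methoxymethyl 6-bromo-5-(methoxymethoxy)-4-oxo-4H-pyran-2-carboxylate | COCOC(=O)c1cc(=O)c(OCOC)c(Br)o1 | intermediate
4 | 4-(benzyloxy)phenylboronic acid | OB(O)c1ccc(OCc2ccccc2)cc1 | starting material
5 | methoxymethyl 6-(4-(benzyloxy)phenyl)-5-(methoxymethoxy)-4-oxo-4H-pyran-2-carboxylate | COCOC(=O)c1cc(=O)c(OCOC)c(-c2ccc(OCc3ccccc3)cc2)o1 | intermediate (not isolated)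
6 | lithium 6-(4-(benzyloxy)phenyl)-5-(methoxymethoxy)-4-oxo-4H-pyran-2-carboxylate | [Li+].[O-]C(=O)c1cc(=O)c(OCOC)c(-c2ccc(OCc3ccccc3)cc2)o1 | intermediate (not isolated)
7 | 6-(4-(benzyloxy)phenyl)-5-(methoxymethoxy)-4-oxo-4H-pyran-2-carboxylic acid | O=C(O)c1cc(=O)c(OCOC)c(-c2ccc(OCc3ccccc3)cc2)o1 | intermediate
8 | isobutyl carbonic 6-(4-(benzyloxy)phenyl)-5-(methoxymethoxy)-4-oxo-4H-pyran-2-carboxylic anhydride | CC(C)COC(=O)OC(=O)c1cc(=O)c(OCOC)c(-c2ccc(OCc3ccccc3)cc2)o1 | intermediate (not isolated)
9 | 2-(4-(benzyloxy)phenyl)-6-(2-diazoacetyl)-3-(methoxymethoxy)-4H-pyran-4-one | [N-]=[N+]=CC(=O)c1cc(=O)c(OCOC)c(-c2ccc(OCc3ccccc3)cc2)o1 | intermediate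
10 | benzyl alcohol | OCc1ccccc1 | starting material
11 | trichloroethylene | ClC=C(Cl)Cl | starting material
12 | potassium benzyloxide | [K+].[O-]Cc1ccccc1 | intermediate (not isolated)
13 | dichloroacetylene | ClC#CCl | intermediate (not isolated)
14 | benzyl (E)-1,2-dichlorovinyl ether | Cl/C=C(/Cl)OCc1ccccc1 | intermediate (not isolated)
15 | benzyl chloroethynyl ether | ClC#COCc1ccccc1 | intermediate (not isolated)
16 | lithium (benzyloxy)ethynide | [Li]C#COCc1ccccc1 | intermediate (not isolated)
17 | benzyl ethynyl ether | C#COCc1ccccc1 | intermediate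
18 | 2-[6-(4-(benzyloxy)phenyl)-5-(methoxymethoxy)-4-oxo-4H-pyran-2-yl]ethenone (pyranonylketene) | O=C=Cc1cc(=O)c(OCOC)c(-c2ccc(OCc3ccccc3)cc2)o1 | intermediate (not isolated)
19 | 3-(benzyloxy)-4-[6-(4-(benzyloxy)phenyl)-5-(methoxymethoxy)-4-oxo-4H-pyran-2-yl]cyclobut-2-en-1-one (racemic) | O=C1C=C(OCc2ccccc2)C1c1cc(=O)c(OCOC)c(-c2ccc(OCc3ccccc3)cc2)o1 | intermediate (not isolated)
20 | 3-(benzyloxy)-4-[6-(4-(benzyloxy)phenyl)-5-(methoxymethoxy)-4-oxo-4H-pyran-2-yl]buta-1,3-dien-1-one, ketene arm and pyranone cis on the C3=C4 bond | O=C=C/C(OCc1ccccc1)=C\c1cc(=O)c(OCOC)c(-c2ccc(OCc3ccccc3)cc2)o1 | intermediate (not isolated)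
21 | 7-(benzyloxy)-2-(4-(benzyloxy)phenyl)-3-(methoxymethoxy)-4aH-chromene-4,5-dione (racemic at C4a) | O=C1C=C(OCc3ccccc3)C=C2OC(-c3ccc(OCc4ccccc4)cc3)=C(OCOC)C(=O)C12 | intermediate (not isolated)
22 | 7-(benzyloxy)-2-(4-(benzyloxy)phenyl)-5-hydroxy-3-(methoxymethoxy)-4H-chromen-4-one | O=c1c(OCOC)c(-c2ccc(OCc3ccccc3)cc2)oc2cc(OCc3ccccc3)cc(O)c12 | intermediate
23 | 7-(benzyloxy)-2-(4-(benzyloxy)phenyl)-3,5-dihydroxy-4H-chromen-4-one | O=c1c(O)c(-c2ccc(OCc3ccccc3)cc2)oc2cc(OCc3ccccc3)cc(O)c12 | intermediate
24 | pyridinium 7-(benzyloxy)-2-(4-(benzyloxy)phenyl)-5-hydroxy-4-oxo-4H-chromen-3-yl sulfate | c1cc[nH+]cc1.[O-]S(=O)(=O)Oc1c(-c2ccc(OCc3ccccc3)cc2)oc2cc(OCc3ccccc3)cc(O)c2c1=O | intermediate (not isolated)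
25 | potassium 7-(benzyloxy)-2-(4-(benzyloxy)phenyl)-5-hydroxy-4-oxo-4H-chromen-3-yl sulfate | [K+].[O-]S(=O)(=O)Oc1c(-c2ccc(OCc3ccccc3)cc2)oc2cc(OCc3ccccc3)cc(O)c2c1=O | intermediate
26 | potassium 5,7-dihydroxy-2-(4-hydroxyphenyl)-4-oxo-4H-chromen-3-yl sulfate | [K+].[O-]S(=O)(=O)Oc1c(-c2ccc(O)cc2)oc2cc(O)cc(O)c2c1=O | intermediate (not isolated)
27 | kaempferol 3-O-sulfate | O=c1c(OS(=O)(=O)O)c(-c2ccc(O)cc2)oc2cc(O)cc(O)c12 | target

**Step count.** Total: 9 steps. Longest linear sequence: 8 steps (steps 1–4 and 6–9, from comenic acid 1); the alkyne branch is step 5.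

**Steps most likely to fail**

1. Step 6 (benzannulation). Light absorbed by the aryl-pyranone chromophore may divert the substrate into pyranone photoisomerisation. The ketene may dimerise or be consumed by adventitious nucleophiles before the ynol ether captures it. On heating, the dienylketene may oligomerise instead of closing onto the pyranone double bond.
   Fallback: setting out from 9, the ketene is generated in the dark and the cascade is divided into two operations. A PhCO2Ag-catalysed Wolff rearrangement of 9 in aqueous THF with Et3N (Arndt–Eistert homologation) should give 2-[6-(4-(benzyloxy)phenyl)-5-(methoxymethoxy)-4-oxo-4H-pyran-2-yl]acetic acid F1. Neutral chlorination with 1-chloro-N,N,2-trimethylprop-1-en-1-amine in CH2Cl2 should give 2-[6-(4-(benzyloxy)phenyl)-5-(methoxymethoxy)-4-oxo-4H-pyran-2-yl]acetyl chloride F2 without touching the MOM acetal. Slow addition of Et3N to F2 and 17 at 0 °C dehydrochlorinates F2 to ketene 18, which is trapped as cyclobutenone 19, a known ketene–alkoxyacetylene cycloaddition. Here 19 is isolated and then heated in toluene at 80 °C, so the route is rejoined at 19 and continues to 22. This fallback removes the photochemical hazards but still relies on the electrocyclic closure onto the pyranone.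

2. Step 5 (ynol ether). Benzylic metalation and Wittig-type rearrangement may compete under excess n-BuLi at −40 °C. The ynol ether may also be lost by sigmatropic rearrangement or oligomerisation during concentration.
   Fallback: setting out from 10, formylation with acetic formic anhydride (HCO2H, Ac2O, pyridine, 0 °C) should give benzyl formate F3. Wittig-type dichloromethylenation of the formate carbonyl (PPh3, CCl4, THF, reflux) should give benzyl 2,2-dichlorovinyl ether F4, which is stable and can be stored. This 1,1-dichloro isomer eliminates with n-BuLi (2.1 equiv) already at −78 °C, so benzylic metalation is suppressed. The resulting lithium acetylide 16 is quenched with MeOH and the cold solution is used directly, rejoining the route at 17.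

3. Step 8 (3-O-sulfation). Conversion of the hindered, hydrogen-bonded 3-hydroxyl may stay incomplete. Forcing conditions may begin to sulfate O5. The ionic product may lose sulfate or material during chromatography.
   Fallback: setting out from 23, the sulfate is introduced as a neutral protected diester. Treatment with 2,2,2-trichloroethyl chlorosulfate, Et3N and DMAP in THF should give 7-(benzyloxy)-2-(4-(benzyloxy)phenyl)-5-hydroxy-4-oxo-4H-chromen-3-yl 2,2,2-trichloroethyl sulfate F5, which can be purified on silica. Transfer hydrogenolysis (10% Pd/C, HCO2NH4, MeOH, 20 °C) then removes the trichloroethyl group and both benzyl ethers in one operation. This should give ammonium 5,7-dihydroxy-2-(4-hydroxyphenyl)-4-oxo-4H-chromen-3-yl sulfate F6, which is protonated cold as in step 9 to rejoin the route at 27.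

**Further compounds**

F1 | step 6 | 2-[6-(4-(benzyloxy)phenyl)-5-(methoxymethoxy)-4-oxo-4H-pyran-2-yl]acetic acid | O=C(O)Cc1cc(=O)c(OCOC)c(-c2ccc(OCc3ccccc3)cc2)o1
F2 | step 6 | 2-[6-(4-(benzyloxy)phenyl)-5-(methoxymethoxy)-4-oxo-4H-pyran-2-yl]acetyl chloride | O=C(Cl)Cc1cc(=O)c(OCOC)c(-c2ccc(OCc3ccccc3)cc2)o1
F3 | step 5 | benzyl formate | O=COCc1ccccc1
F4 | step 5 | benzyl 2,2-dichlorovinyl ether | ClC(Cl)=COCc1ccccc1
F5 | step 8 | 7-(benzyloxy)-2-(4-(benzyloxy)phenyl)-5-hydroxy-4-oxo-4H-chromen-3-yl 2,2,2-trichloroethyl sulfate | O=c1c(OS(=O)(=O)OCC(Cl)(Cl)Cl)c(-c2ccc(OCc3ccccc3)cc2)oc2cc(OCc3ccccc3)cc(O)c12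
F6 | step 8 | ammonium 5,7-dihydroxy-2-(4-hydroxyphenyl)-4-oxo-4H-chromen-3-yl sulfate | [NH4+].[O-]S(=O)(=O)Oc1c(-c2ccc(O)cc2)oc2cc(O)cc(O)c2c1=O
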